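- Time comes first: this flask runs for 30 h, and I follow one substrate molecule through that time.

substrate 0.11 M; first nucleophile 0.121 M; second nucleophile 0.0550 M; time 30 h

    substrate → intermediate (k1 = 0.57 min⁻¹)
    first nucleophile + intermediate → target (k2 = 130 L mol⁻¹ min⁻¹)
    second nucleophile + intermediate → other capture product (k3 = 98 L mol⁻¹ min⁻¹)
    intermediate → solvolysis product (k4 = 8.1 min⁻¹)
    target → over-reaction product (k5 = 0.094 min⁻¹)
    target ⇌ isomer of the product (K6 = 1.3, k6 = 0.27 min⁻¹)
    crystals ⇌ target, rate k7*(cs7 - [target]) while solid is left; crystals form when [target] > cs7 (cs7 = 0.050 M, k7 = 39 min⁻¹)

- what is said of target includes crystals
- crystals is a solid; its amount is given per volume of the solution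
- the reaction counts as stopped when no species that holds the substrate changes by six tenths of a point or more over the second half of the time
- run time (flask): 30 h

- why nothing more happens at 30 h, or that something still does (it is still moving / the second nucleophile has run out first / the first nucleophile has run out first / forward and back rates have come level / all of the substrate has reacted)
- how much of the substrate has reacted by 30 h
- how much over-reaction product there is at 30 h, in percent of the substrate charged

- The substrate's half-life is 1.22 min, far shorter than the run, so I expect 100% reacted and the ending to be that all of the substrate has reacted.
- Each intermediate molecule then stands at a fork, and it lives 0.0342 min, far shorter than the substrate's lifetime. With the nucleophiles held at their charges, its pseudo-first-order exits run at 15.7 min⁻¹ to target, 5.39 min⁻¹ to other capture product and 8.1 min⁻¹ to solvolysis product, so target's chance is 53.8% and other capture product's is 18.4%.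
- The weak link is those held charges, since capture consumes the nucleophiles. I reforge it with the means of start and end: c(first nucleophile) = 0.0914 M and c(second nucleophile) = 0.0449 M. This gives 48.7%, the capture share, the chance that an intermediate molecule becomes target at mean nucleophile concentrations.
- Target and isomer of the product equilibrate, so their pool drains to over-reaction product with a lifetime of 24.5 min, far shorter than the run. Any crystals dissolve again while c(target) lies below 0.050 M, so I commit to 48.7% over-reaction product.
- The forecast gives all of the substrate has reacted, 100% and 48.8%, saying of the crystals and the isomer that “both feed back into the target, which drains irreversibly”.
- This flask gives all of the substrate has reacted, with 100% reacted and 48.9% over-reaction product. Half of its turnover to over-reaction product is done by 0.290 h, far sooner than 30 h. At 6.00 h over-reaction product already stands at 48.9%, and at 300 h it stands at 48.9%. The capture share leaves 55.7% of the first nucleophile here, and the flask holds 56%. For the neighbour charged with 0.21 M, the first pass gives 66.9%, the mean correction with that neighbour's own means of both nucleophiles gives 63.8%, and that neighbour ends at 63.8%.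

The constants used here were set for the occasion; the result is computed.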